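## The problem

The target, (2S)-5-hydroxy-7-(3-methylbut-2-enyloxy)-8-(3-methylbut-2-enyl)flavanone (15), is a chroman-4-one. A phloroglucinol-type ring A is fused through C4a and C8a to the oxygen ring C, and ring B is a plain phenyl group on C2. Ring A carries four different neighbours in a row (chelated OH at C5, H at C6, prenyl ether at O7, C-prenyl at C8), so O5 must be told from O7 and C8 from C6. The only stereocentre is C2 (S); nothing else in the molecule can relay it, so it has to come from a catalyst. It is also fragile: once C4 is a ketone, base opens ring C by retro-oxa-Michael reaction to the 2'-hydroxychalcone and C2 is lost. The two prenyl groups tolerate neither hydrogenolysis nor strong acid (ether cleavage, cyclisation onto a neighbouring phenol) and should therefore arrive last. The feature that makes the key step possible lies in ring C: O1–C2 and C3–C4 flank a C2–C3 unit that is styrene, O1 is the phenol oxygen and C4 the formyl carbon of a salicylaldehyde, and C4 then needs only one oxidation to become the ketone. A second useful feature is that C8 is para to O5 and O5 is peri to the C4 carbonyl, so a prenyl group can be passed from O5 to C8 by a chelation-triggered sigmatropic relay.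

## Retrosynthesis

**15 from 13.** The C8–CH2 bond of the C-prenyl group is cut and the prenyl unit is returned to O5, giving (2S)-5,7-bis(prenyloxy)flavanone 13. The forward reaction is a para-Claisen–Cope rearrangement through the C6 dienone 14. Direct C-prenylation of a 5,7-dihydroxyflavanone gives no C6/C8 control and needs base or strong acid, both of which threaten C2. In 13 the two ring A oxygens carry the same group, so both prenyl units come from one operation. The forward step must activate only the chelated 5-ether, carry the allyl unit on from C6 to C8 before the dienone enolises, and leave C2 alone.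

**13 from 11 and 12.** The two O–CH2 bonds are cut to (2S)-pinocembrin 11 and 3-methylbut-2-en-1-ol 12. A Mitsunobu etherification is preferred to bromide and carbonate because it is free of base. The forward step must reach the chelated 5-hydroxyl as well as the acidic 7-hydroxyl.

**11 from 10.** The free phenols are traced to the bis(benzyl ether) 10. Prenyl ethers cannot be carried from the start: they are acid-labile, and their electron-rich alkenes would trap the cationic intermediate of the ring-forming step. Acetal protecting groups would not survive that acid either. Benzyl ethers are inert there and come off by hydrogenolysis, which is why deprotection must precede prenylation.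

**10 from 8 via 9.** The C4 carbonyl is taken back to the carbinol 9 and then to the methyl ether 8. The three oxygens ortho and para to C4a make the C4–OMe bond easy to hydrolyse, and oxidation of the benzylic alcohol is routine. This costs two steps.

**8 from 3, 4 and 5.** The O1–C2 and C3–C4 bonds are cut together. This leads to salicylaldehyde 3, styrene 4 and trimethyl orthoformate 5, by way of acetal 6 and the methoxy ortho-quinone methide 7. The neighbouring disconnections build ring C and C2 in separate events: oxa-Michael closure of a chalcone makes only O1–C2, and aryl addition to a chromone makes only C2–C1'. Here the ring, both bonds and the stereocentre arise in one convergent step from achiral components. The forward step asks a chiral counter-anion to choose one face of the oxocarbenium ion and asks for endo addition. C4 is temporary, but it is not a bystander: the endo rule ties the C2 configuration to the C4 face, so a trans isomer formed by exo addition would carry the wrong C2. The cis adduct is therefore purified before C4 is erased.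

**3 from 1 and 2.** Two O–benzyl bonds are cut to 2,4,6-trihydroxybenzaldehyde 1 and benzyl bromide 2. The hydrogen bond between one ortho hydroxyl and the formyl group provides the selectivity.

## Roads not taken

Alternative 1: The cut is the C3–C4 bond of ring C. The thioester A1, S-(pyridin-2-yl) 2-[(1R)-2-iodo-1-phenylethoxy]-4,6-bis(methoxymethoxy)benzothioate, would be closed by nickel-catalysed cross-electrophile coupling (NiBr2(dme), a bipyridine ligand, an organic reductant). The acyl carbon and the primary iodide carbon are joined to give (S)-5,7-bis(methoxymethoxy)flavanone A2.
- Merits: the ketone appears at its final oxidation level, the stereocentre is bought from an established asymmetric reduction, and the acetal protecting groups come off without hydrogen. No redox adjustment follows ring closure.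
- Weak points: A1 is a β-aryloxy alkyl iodide. On reduction, the alkyl radical or alkylnickel species has an aryloxide leaving group on the next carbon, and Boord-type fragmentation to styrene and the phenolate should compete at the very moment of bond formation. Making A1 needs etherification of a chelated, hindered salicylate phenol at a benzylic carbinol with clean inversion, plus thioester and iodide installation, about six steps before ring C exists. A six-membered acyl–alkyl reductive closure of this kind has no close precedent.
- Comparison: the origin of the stereocentre is more secure than in an untested enantioselective cycloaddition, and that is a real advantage. Against it the chosen plan sets a ring-forming step whose achiral version is established, roughly three fewer steps to the flavanone, and a failure mode (low enantioselectivity) that resolution can repair, whereas fragmentation of A1 cannot be repaired.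

Alternative 2: The cuts are O–C8a and C4–C4a, so ring A is attached to the three-carbon chain by aryne insertion into a carboxylic acid. 3,5-Bis(benzyloxy)benzyne A4, released by fluoride from an ortho-silylaryl triflate, would be attacked by the carboxylate of (R)-3-phenyl-3-(triisopropylsilyloxy)propanoic acid A3 at the aryne carbon away from the flanking benzyloxy group. The aryl anion then takes the acyl group, giving the ortho-hydroxyaryl ketone A5. Desilylation and closure with inversion would converge on flavanone 10.
- Merits: regiochemistry is guided by the distortion of the 3-alkoxyaryne, the stereocentre comes from reliable asymmetric aldol or hydrogenation chemistry, and the carbonyl is already in place.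
- Weak points: the key step closes no ring. The closure that remains is a displacement at a benzylic carbinol β to an aryl ketone, where dehydration to the chalcone is the easy path and leads to racemic flavanone. The aryne precursor takes four to five steps on its own. Aryl ester formation without acyl transfer, and protonation of the aryl anion, are side channels.
- Comparison: the stereocentre is proven rather than hoped for, which the chosen plan cannot claim. The chosen plan answers with about half the step count to 10 and with ring and stereocentre formed in the same event, so no open-chain β-oxygenated ketone is ever handled.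

Alternative 3: The cut is C4–C4a. (S)-3-[3,5-Bis(benzyloxy)phenoxy]-3-phenylpropanoic acid A6, activated as a mixed anhydride or acid chloride, would acylate the arene ortho to the ether oxygen and give (S)-5,7-bis(benzyloxy)flavanone A7, identical with 10.
- Merits: intramolecular acylation of a phloroglucinol-type ring is fast and belongs to a well-known class. The symmetry of the aryloxy ring removes any regiochemical question. The ketone is delivered directly, so the two redox steps of the chosen plan are saved.
- Weak points: the stereocentre of A6 is a benzylic aryl ether β to the activated acyl group. Loss of the phenoxide (retro-oxa-Michael, giving a cinnamate) and acid-induced ionisation both erode it, during the closure and already during ester hydrolysis on the way to A6. A6 itself needs a Mitsunobu inversion at a benzylic β-hydroxy ester, which is prone to elimination.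
- Comparison: in precedent this is the safest of the four roads, and it reaches the flavanone in a similar number of steps. The chosen plan sets against it the catalytic creation of C2 from achiral feedstock without stoichiometric chiral material, the absence of any intermediate with a leaving group β to an activated carbonyl before the ring exists, and the value of the new enantioselective three-component ring synthesis.

Key step: step 2

The catalyst enantiomer is chosen to deliver the 2S,4S adduct.

## Route

Step 1
Reactants: 1 2,4,6-trihydroxybenzaldehyde; 2 benzyl bromide
Product: 3 2-hydroxy-4,6-bis(benzyloxy)benzaldehyde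
Conditions: BnBr (2.1 equiv), K2CO3 (2.2 equiv), DMF, 0 °C to rt
Reagents that add atoms: benzyl bromide 2, BrCc1ccccc1
Why: Williamson etherification; the 4-hydroxyl (para to the formyl group, most acidic, not chelated) and one ortho hydroxyl react, after which the remaining ortho hydroxyl is locked in a hydrogen bond to the aldehyde and is the least nucleophilic oxygen, so a controlled amount of bromide stops at the bis-ether.

Step 2
Reactants: 3 2-hydroxy-4,6-bis(benzyloxy)benzaldehyde; 4 styrene; 5 trimethyl orthoformate
Product: 8 (2S,4S)-5,7-bis(benzyloxy)-4-methoxyflavan (2,4-cis), via dimethyl acetal 6 (not isolated), via methoxy ortho-quinone methide 7 (not isolated)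
Conditions: 4 (3 equiv), 5 (1.3 equiv), 3,3'-bis(2,4,6-triisopropylphenyl)-1,1'-binaphthyl-2,2'-diyl N-triflylphosphoramide (10 mol%, as the single enantiomer selected for 8), 5 Å MS, toluene, −40 to 0 °C
Reagents that add atoms: styrene 4, C=Cc1ccccc1; trimethyl orthoformate 5, COC(OC)OC
Why: Proposed new method: the chiral acid converts 3 and 5 into acetal 6 and then ionises it to the O-methyl oxocarbenium ion (protonated 7), which is held to the phosphoramide anion through the phenol hydrogen bond; the closest known reaction type is the achiral acid-promoted three-component hetero-Diels–Alder reaction of salicylaldehydes, orthoformates and styrenes to 2,4-cis-4-alkoxy-2-arylchromans, together with chiral phosphoric acid catalysis of ortho-quinone methide cycloadditions. Ring C closes by an inverse-electron-demand, strongly asynchronous [4+2] addition in which the styrene terminus bonds to the methide carbon (C3–C4) ahead of the benzylic carbon bonding to the phenol oxygen (O1–C2). C4 is set by the face of the oxocarbenium ion left open by the 3,3'-aryl groups of the catalyst, and C2 follows from the endo orientation of the phenyl group, which gives the 2,4-cis relationship and hence 2S from 4S. Regiochemistry is secured by the polarity match between the electrophilic methide carbon and the nucleophilic CH2 of styrene. The two benzyloxy groups stabilise the cation enough for it to form below 0 °C and, having no alkene, cannot intercept it. The selectivity needed is enantiofacial and endo; the minor trans isomer, which may carry 2R, is removed by chromatography before C4 is erased.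

Step 3
Reactants: 8 (2S,4S)-5,7-bis(benzyloxy)-4-methoxyflavan
Product: 9 (2S)-5,7-bis(benzyloxy)flavan-4-ol (mixture of C4 epimers)
Conditions: TsOH·H2O (5 mol%), THF/H2O 3:1, high dilution, rt
Reagents that add atoms: water, O
Why: Acid-catalysed SN1 hydrolysis of a benzylic methyl ether; the C4 cation is stabilised by O1, O5 and O7, and the large excess of water at high dilution drives ether to alcohol while suppressing intermolecular arylation. The epimer mixture at C4 is of no consequence because C4 becomes trigonal in step 4, and C2 is not ionised under these conditions.

Step 4
Reactants: 9 (2S)-5,7-bis(benzyloxy)flavan-4-ol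
Product: 10 (2S)-5,7-bis(benzyloxy)flavanone
Conditions: Dess–Martin periodinane (1.3 equiv), NaHCO3 (3 equiv), CH2Cl2, 0 °C to rt
Reagents that add atoms: none
Why: Dess–Martin oxidation of a secondary benzylic alcohol; the hydrogencarbonate buffer keeps the medium from ionising the acid-labile carbinol, and the non-basic conditions leave C2 of the flavanone untouched.

Step 5
Reactants: 10 (2S)-5,7-bis(benzyloxy)flavanone
Product: 11 (2S)-5,7-dihydroxyflavanone ((S)-pinocembrin)
Conditions: H2 (1 atm), 10% Pd/C, EtOAc/MeOH 1:1, rt
Reagents that add atoms: none
Why: Catalytic hydrogenolysis of aryl benzyl ethers, routine on benzyl-protected flavanones; the reaction is stopped at full debenzylation so that the benzylic C2–O1 bond is not cleaved, and the neutral medium preserves C2.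

Step 6
Reactants: 11 (2S)-5,7-dihydroxyflavanone; 12 3-methylbut-2-en-1-ol
Product: 13 (2S)-5,7-bis(3-methylbut-2-enyloxy)flavanone
Conditions: 12 (3 equiv), PPh3 (3 equiv), DIAD (3 equiv), THF, 0 °C to rt
Reagents that add atoms: 3-methylbut-2-en-1-ol 12, CC(C)=CCO
Why: Double Mitsunobu etherification with a primary allylic alcohol; the acidic 7-hydroxyl reacts first and the chelated 5-hydroxyl follows with excess reagent, attack occurring at the primary carbon of the alkoxyphosphonium ion without allylic transposition. No base is present, so the flavanone cannot open to the chalcone and C2 is retained.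

Step 7
Reactants: 13 (2S)-5,7-bis(3-methylbut-2-enyloxy)flavanone
Product: 15 (2S)-5-hydroxy-7-(3-methylbut-2-enyloxy)-8-(3-methylbut-2-enyl)flavanone, via C6 reverse-prenyl dienone 14 (not isolated)
Conditions: Eu(fod)3 (europium tris(6,6,7,7,8,8,8-heptafluoro-2,2-dimethyloctane-3,5-dionate), 10 mol%), CHCl3, 60 °C
Reagents that add atoms: none
Why: Europium-catalysed para-Claisen–Cope rearrangement of a 5-prenyloxyflavanone; chelation of the trivalent europium centre between the C4 carbonyl and O5 activates only that ether, a [3,3] shift places the inverted allyl unit on C6 (dienone 14), and a Cope [3,3] shift carries it to C8 with normal prenyl connectivity before tautomerisation to the chelated 5-phenol. The 7-ether is not chelated and stays, and the mild Lewis acid does not touch C2.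

## Compound list

1 | 2,4,6-trihydroxybenzaldehyde | O=Cc1c(O)cc(O)cc1O | starting material
2 | benzyl bromide | BrCc1ccccc1 | starting material
3 | 2-hydroxy-4,6-bis(benzyloxy)benzaldehyde | O=Cc1c(O)cc(OCc2ccccc2)cc1OCc1ccccc1 | intermediate
4 | styrene | C=Cc1ccccc1 | starting material
5 | trimethyl orthoformate | COC(OC)OC | starting material
6 | 3,5-bis(benzyloxy)-2-(dimethoxymethyl)phenol (dimethyl acetal, formed in the flask) | COC(OC)c1c(O)cc(OCc2ccccc2)cc1OCc1ccccc1 | intermediate
7 | 3,5-bis(benzyloxy)-6-(methoxymethylidene)cyclohexa-2,4-dien-1-one (methoxy ortho-quinone methide, formed in the flask, reacting as its O-protonated form) | COC=C1C(=O)C=C(OCc2ccccc2)C=C1OCc1ccccc1 | intermediate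
8 | (2S,4S)-5,7-bis(benzyloxy)-4-methoxy-2-phenylchroman (2,4-cis-4-methoxyflavan) | CO[C@H]1C[C@@H](c2ccccc2)Oc2cc(OCc3ccccc3)cc(OCc3ccccc3)c12 | intermediate
9 | (2S)-5,7-bis(benzyloxy)-2-phenylchroman-4-ol (flavan-4-ol, both C4 epimers) | OC1C[C@@H](c2ccccc2)Oc2cc(OCc3ccccc3)cc(OCc3ccccc3)c12 | intermediate
10 | (2S)-5,7-bis(benzyloxy)-2-phenylchroman-4-one | O=C1C[C@@H](c2ccccc2)Oc2cc(OCc3ccccc3)cc(OCc3ccccc3)c12 | intermediate
11 | (2S)-5,7-dihydroxy-2-phenylchroman-4-one ((S)-pinocembrin) | O=C1C[C@@H](c2ccccc2)Oc2cc(O)cc(O)c12 | intermediate
12 | 3-methylbut-2-en-1-ol | CC(C)=CCO | starting material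
13 | (2S)-5,7-bis[(3-methylbut-2-en-1-yl)oxy]-2-phenylchroman-4-one | O=C1C[C@@H](c2ccccc2)Oc2cc(OCC=C(C)C)cc(OCC=C(C)C)c12 | intermediate
14 | (2S)-6-(2-methylbut-3-en-2-yl)-7-[(3-methylbut-2-en-1-yl)oxy]-2-phenyl-2,3-dihydrochromene-4,5(6H)-dione (C6 configuration undefined, formed in the flask) | O=C1C[C@@H](c2ccccc2)OC2=C1C(=O)C(C(C)(C)C=C)C(OCC=C(C)C)=C2 | intermediate
15 | (2S)-5-hydroxy-7-[(3-methylbut-2-en-1-yl)oxy]-8-(3-methylbut-2-en-1-yl)-2-phenylchroman-4-one | CC(C)=CCOc1cc(O)c2c(c1CC=C(C)C)O[C@H](c1ccccc1)CC2=O | target

## Step count and risk

Total step count: 7. Longest linear sequence: 7 steps (1 to 15).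

**Step 2 (key step, the one new method of the route).**
- What may go wrong:
  - Poor facial discrimination, because styrene offers the chiral anion no hydrogen-bonding handle.
  - Erosion of the cis preference by exo addition, which mixes C2 configurations.
  - Friedel–Crafts oligomerisation, in which the electron-rich ring A of the product or of 3 attacks the oxocarbenium ion.
  - Sluggish addition, because the cation is strongly stabilised.
  - Deactivation of the catalyst by methyl transfer from the orthoformate-derived cation.
- First variation within the step: a more acidic, more confined catalyst (an imidodiphosphorimidate) and slow addition of 3.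
- Fallback, known chemistry, from 3 back to 10. The three-component cycloaddition is run with Sc(OTf)3 in CH2Cl2 to give racemic 2,4-cis-5,7-bis(benzyloxy)-4-methoxyflavan F1. This is hydrolysed as in step 3 to racemic 5,7-bis(benzyloxy)flavan-4-ol F2 and oxidised as in step 4 to racemic 5,7-bis(benzyloxy)flavanone F3. F3 is resolved kinetically by asymmetric transfer hydrogenation (RuCl[(R,R)-TsDPEN](p-cymene), HCO2H/NEt3, taken just past half conversion). The catalyst enantiomer is the one that consumes the 2R ketone, expected to be the (R,R) complex by analogy with simple aryl ketones. The 2R ketone is reduced to (2R,4R)-5,7-bis(benzyloxy)flavan-4-ol F4, which is separated by chromatography, and the unreacted ketone is 10. The price is half of the material.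

**Step 7.**
- What may go wrong:
  - Enolisation of dienone 14 before the Cope shift, which leaves a 1,1-dimethylallyl group on C6.
  - Lewis-acid-induced loss of a prenyl ether.
  - Slow ring-opening and reclosure of the chelated flavanone, which would lower the enantiomeric purity.
- Fallback, from 11 back to 15. It moves the rearrangement onto the substrate type for which it is established, with a non-migrating acyl group on O7, and installs the O7 prenyl ether last.
  - Selective acetylation of the unchelated 7-hydroxyl (Ac2O, 1 equiv, pyridine, 0 °C) gives (2S)-7-acetoxy-5-hydroxyflavanone F5.
  - Mitsunobu etherification with 12 gives (2S)-7-acetoxy-5-(3-methylbut-2-enyloxy)flavanone F6.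
  - Eu(fod)3 in CHCl3 at 60 °C gives (2S)-7-acetoxy-5-hydroxy-8-(3-methylbut-2-enyl)flavanone F7.
  - Mild deacetylation (NH4OAc, aqueous MeOH, rt) gives (2S)-5,7-dihydroxy-8-(3-methylbut-2-enyl)flavanone F8.
  - A Mitsunobu reaction with one equivalent of 12 etherifies the more acidic 7-hydroxyl and gives 15.

**Step 3.**
- What may go wrong: the C4 cation may lose the C3 proton (flav-3-ene formation), or it may be captured by ring A of a second molecule instead of by water.
- Fallback, from 8 directly to 10, bypassing 9: oxidative cleavage with DDQ in CH2Cl2/pH 7 buffer. Hydride abstraction from C4 gives the O-methyl oxocarbenium ion, which water converts through the hemiketal into the ketone with loss of methanol. No new compound is made.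

**Step 6.**
- What may go wrong: incomplete etherification of the chelated 5-hydroxyl, so that the reaction stalls at the mono-ether, and a difficult separation from the phosphine oxide.
- Fallback, from 11 back to 13, in two stages with a different mode of activation for the second. A Mitsunobu reaction with one equivalent of 12 gives (2S)-5-hydroxy-7-(3-methylbut-2-enyloxy)flavanone F9. The 5-hydroxyl is then alkylated with 1-bromo-3-methylbut-2-ene and Ag2O in CH2Cl2, a silver-assisted alkylation that needs no soluble base.

**Step 1.**
- What may go wrong: over-alkylation to the tribenzyl ether and C-benzylation of the phloroglucinol nucleus.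
- Fallback, from 1 back to 3. Exhaustive benzylation (BnBr, K2CO3, DMF) gives 2,4,6-tris(benzyloxy)benzaldehyde F10. One ortho benzyl group is then removed under chelation control with MgBr2·OEt2 in toluene/ether; the magnesium phenoxide chelate that forms protects the second ortho ether.

Should the enantiomeric purity need raising, recrystallisation would be tried at the stage of 10 or 11.

## Further compounds

F1 | step 2 | racemic 2,4-cis-5,7-bis(benzyloxy)-4-methoxyflavan | COC1CC(c2ccccc2)Oc2cc(OCc3ccccc3)cc(OCc3ccccc3)c12
F2 | step 2 | racemic 5,7-bis(benzyloxy)flavan-4-ol | OC1CC(c2ccccc2)Oc2cc(OCc3ccccc3)cc(OCc3ccccc3)c12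
F3 | step 2 | racemic 5,7-bis(benzyloxy)flavanone | O=C1CC(c2ccccc2)Oc2cc(OCc3ccccc3)cc(OCc3ccccc3)c12
F4 | step 2 | (2R,4R)-5,7-bis(benzyloxy)flavan-4-ol | O[C@@H]1C[C@H](c2ccccc2)Oc2cc(OCc3ccccc3)cc(OCc3ccccc3)c12
F5 | step 7 | (2S)-7-acetoxy-5-hydroxyflavanone | CC(=O)Oc1cc(O)c2c(c1)O[C@H](c1ccccc1)CC2=O
F6 | step 7 | (2S)-7-acetoxy-5-(3-methylbut-2-enyloxy)flavanone | CC(=O)Oc1cc(OCC=C(C)C)c2c(c1)O[C@H](c1ccccc1)CC2=O
F7 | step 7 | (2S)-7-acetoxy-5-hydroxy-8-(3-methylbut-2-enyl)flavanone | CC(=O)Oc1cc(O)c2c(c1CC=C(C)C)O[C@H](c1ccccc1)CC2=O
F8 | step 7 | (2S)-5,7-dihydroxy-8-(3-methylbut-2-enyl)flavanone | CC(C)=CCc1c(O)cc(O)c2c1O[C@H](c1ccccc1)CC2=O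
F0 | step 3 | none | none
F9 | step 6 | (2S)-5-hydroxy-7-(3-methylbut-2-enyloxy)flavanone | CC(C)=CCOc1cc(O)c2c(c1)O[C@H](c1ccccc1)CC2=O
F10 | step 1 | 2,4,6-tris(benzyloxy)benzaldehyde | O=Cc1c(OCc2ccccc2)cc(OCc2ccccc2)cc1OCc1ccccc1
A1 | alternative 1 | S-(pyridin-2-yl) 2-[(1R)-2-iodo-1-phenylethoxy]-4,6-bis(methoxymethoxy)benzothioate | O=C(Sc1ccccn1)c1c(OCOC)cc(OCOC)cc1O[C@H](c1ccccc1)CI
A2 | alternative 1 | (S)-5,7-bis(methoxymethoxy)flavanone | COCOc1cc(OCOC)c2c(c1)O[C@H](c1ccccc1)CC2=O
A3 | alternative 2 | (R)-3-phenyl-3-(triisopropylsilyloxy)propanoic acid | CC(C)[Si](C(C)C)(C(C)C)O[C@@H](c1ccccc1)CC(=O)O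
A4 | alternative 2 | 3,5-bis(benzyloxy)benzyne | C1(OCc2ccccc2)=CC(OCc2ccccc2)=CC#C1
A5 | alternative 2 | (R)-1-[2-hydroxy-4,6-bis(benzyloxy)phenyl]-3-phenyl-3-(triisopropylsilyloxy)propan-1-one | CC(C)[Si](C(C)C)(C(C)C)O[C@@H](c1ccccc1)CC(=O)c1c(O)cc(OCc2ccccc2)cc1OCc1ccccc1
A6 | alternative 3 | (S)-3-[3,5-bis(benzyloxy)phenoxy]-3-phenylpropanoic acid | O=C(O)C[C@@H](c1ccccc1)Oc1cc(OCc2ccccc2)cc(OCc2ccccc2)c1
A7 | alternative 3 | (S)-5,7-bis(benzyloxy)flavanone (identical with 10) | O=C1C[C@@H](c2ccccc2)Oc2cc(OCc3ccccc3)cc(OCc3ccccc3)c12
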